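**Retrosynthetic overview** (germacrane numbering: ring C1–C10, methyls C14 on C10 and C15 on C4, lactone C11(=C13)–C12)

1. Feature: in the ten-membered carbocycle C1–C10 the C1/C10 syn-diol is a masked E C1=C10 alkene. With Z C4=C5 and oxygen at C3, C6 and C8, the ring is the [3,3] image of a trans-1,2-dialkenylcyclohexenol. Its atoms C1–C6, C15 and the isopropenyl unit C9/C10/C14 are those of (R)-carvone.
2. End game, with no base once the C3 ketone is present: OsO4 on C1=C10 comes last, the C3 ketone comes from the carveol oxygen, and C13 comes from Mannich methylenation of the lactone.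
3. γ-Lactone (C6–O–C12): closed from O6 and a C7 acetic arm. C7 is set by alkylating the C8-alkoxide/C6-enolate dianion. C6 and the C8 isobutyrate are set together by an Evans–Tishchenko reduction with isobutyraldehyde.
4. Ten-membered ring: anionic oxy-Cope ring expansion (C8–C9 made, C1–C6 cut). The substrate is the adduct of an (E)-2-(4-methoxybenzyloxy)vinyl metal with the C6 enone, which comes from carvone by Luche reduction, silylation and allylic oxidation.
5. Ring order: cyclohexene of carvone (given), then the ten-membered ring (step 8), then the γ-lactone (step 12).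

Key step: step 8

Assumption: the target is taken as the open 3-keto-1,10-diol of the given SMILES; its possible ring–chain tautomerism with the 3,10-hemiketal needs no separate step.

**Route**

Step 1
Reactants: 1 (R)-carvone
Product: 2 (1R,5R)-cis-carveol (OH cis to isopropenyl)
Conditions: NaBH4, CeCl3·7H2O, MeOH, 0 °C
Reagents that add atoms: none
Why: Luche reduction adds hydride 1,2 only, and axial delivery to the half-chair with the equatorial isopropenyl group gives the equatorial cis alcohol (C3, a temporary centre that is later oxidised).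

Step 2
Reactants: 2 (1R,5R)-cis-carveol
Product: 3 cis-carveol tert-butyldimethylsilyl ether
Conditions: TBSCl, imidazole, DMF, rt
Reagents that add atoms: tert-butyldimethylsilyl chloride, CC(C)(C)[Si](C)(C)Cl
Why: Imidazole-promoted silylation of a secondary allylic alcohol touches no stereocentre and gives an ether that survives organometals, KH, amide bases and DDQ.

Step 3
Reactants: 3 cis-carveol tert-butyldimethylsilyl ether
Product: 4 (4R,6R)-4-(tert-butyldimethylsilyloxy)-3-methyl-6-(prop-1-en-2-yl)cyclohex-2-en-1-one (ketone carbon = C6)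
Conditions: CrO3, 3,5-dimethylpyrazole, CH2Cl2, −20 °C
Reagents that add atoms: chromium trioxide, O=[Cr](=O)=O
Why: Allylic oxidation with the CrO3–3,5-dimethylpyrazole complex takes the only ring methylene allylic to the trisubstituted alkene (C6) to the enone, because the bulky silyl ether shields C3–H and the isopropenyl group is less reactive, and C1 is safe because the cis-1,3-diequatorial isomer is also the stable one.

Step 4
Reactants: 5 4-methoxybenzyl alcohol; 6 trichloroethylene
Product: 7 (E)-1,2-dichlorovinyl 4-methoxybenzyl ether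
Conditions: KH, THF, 0 °C; 6, −50 °C → rt
Reagents that add atoms: trichloroethylene 6, ClC=C(Cl)Cl
Why: Base-induced loss of HCl from 6 gives dichloroacetylene, to which the potassium alkoxide adds anti, the standard addition–elimination entry to dichlorovinyl ethers.

Step 5
Reactants: 7 (E)-1,2-dichlorovinyl 4-methoxybenzyl ether
Product: 9 ethynyl 4-methoxybenzyl ether, via lithium acetylide 8 (not isolated)
Conditions: n-BuLi (2.2 equiv), Et2O, −78 → −40 °C; H2O, −78 °C; kept below rt and used at once
Reagents that add atoms: none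
Why: β-Elimination of HCl followed by chlorine–lithium exchange is the established route from dichlorovinyl ethers to alkynyl ethers, and cold handling avoids the thermal [3,3] shift of benzyl alkynyl ethers.

Step 6
Reactants: 9 ethynyl 4-methoxybenzyl ether
Product: 11 (E)-2-iodovinyl 4-methoxybenzyl ether, via alkenylzirconocene chloride 10 (not isolated)
Conditions: Cp2Zr(H)Cl, THF, 0 °C → rt; I2, −78 °C
Reagents that add atoms: iodine, II
Why: Hydrozirconation with the Schwartz reagent adds H and Zr syn with the metal on the terminal carbon, and iodinolysis proceeds with retention, which fixes the E enol ether geometry.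

Step 7
Reactants: 11 (E)-2-iodovinyl 4-methoxybenzyl ether; 4 enone
Product: 14 (1R,4R,6R)-4-(tert-butyldimethylsilyloxy)-1-[(E)-2-(4-methoxybenzyloxy)vinyl]-3-methyl-6-(prop-1-en-2-yl)cyclohex-2-en-1-ol (alkenyl groups trans; OH cis to isopropenyl), via E-alkenyllithium 12 (not isolated), via alkenylcerium dichloride 13 (not isolated)
Conditions: 11, t-BuLi (2 equiv), Et2O, −78 °C; CeCl3, THF, −78 °C; 4, −78 °C; aq NH4Cl
Reagents that add atoms: iodide 11 as alkenyl donor, COc1ccc(CO/C=C/I)cc1
Why: Iodine–lithium exchange at −78 °C retains the E geometry and outruns loss of alkoxide, and the weakly basic, bulky organocerium reagent adds 1,2 to the enolisable ketone along the equatorial trajectory on the face away from the isopropenyl and silyloxy groups, as alkenyl metals do with 2-substituted cyclohexanones, which sets C6 (R).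

Step 8
Reactants: 14 trans-1,2-dialkenylcyclohexenol
Product: 17 (2Z,4R,6E,9R)-4-(tert-butyldimethylsilyloxy)-9-(4-methoxybenzyloxy)-3,7-dimethylcyclodeca-2,6-dien-1-one (germacrane locants: 6-one 3-OTBS 8-OPMB 1(10)E 4Z), via potassium alkoxide 15 (not isolated), via potassium enolate 16 (not isolated)
Conditions: KH, 18-crown-6, THF, 0 °C → rt; cannulated into AcOH, THF, −78 °C
Reagents that add atoms: none
Why: KH deprotonates the tertiary alcohol and 18-crown-6 frees the anion, so alkoxide 15 undergoes the charge-accelerated [3,3] shift in which C8–C9 forms as C1–C6 breaks; this is an anionic oxy-Cope rearrangement, and the closest known type is the six-to-ten ring expansion of alkenyl adducts of 6-isopropenylcyclohexenones. The ten-membered ring is not closed end to end but arises by four-atom expansion of the cyclohexene through a chair transition state shaped like a trans-decalin, with C2 and C5 equatorial and O− and H-1 axial. Equatorial C2 makes C1=C10 E, and the E enol ether places the OPMB group equatorial at C8, so the carvone centre C1, which is lost in this step, is relayed to C8 (R). Periselectivity is needed between the two 3-oxido-1,5-diene arrays at C6, and only the exocyclic enol ether can reach C9 of the equatorial isopropenyl group in a chair, because the endocyclic C4=C5 is held away from it. Chemoselectivity is needed against E1cB loss of 4-methoxybenzyl oxide from enolate 16: in this ring-trans enolate the C8–C9 ring bond stands perpendicular to the enolate plane, which keeps C8–O near the nodal plane, and the cold acetic acid quench keeps the enolate short-lived while leaving C3 untouched.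

Step 9
Reactants: 17 ten-membered dienone PMB ether
Product: 18 (2Z,4R,6E,9R)-4-(tert-butyldimethylsilyloxy)-9-hydroxy-3,7-dimethylcyclodeca-2,6-dien-1-one (8-hydroxy-6-ketone)
Conditions: DDQ, CH2Cl2/pH 7 buffer, 0 °C
Reagents that add atoms: none
Why: Oxidative cleavage of the electron-rich benzyl ether by DDQ under buffered conditions spares the silyl ether, the enone and both alkenes and leaves C8 untouched.

Step 10
Reactants: 18 8-hydroxy-6-ketone; 19 tert-butyl bromoacetate
Product: 21 (3R,7R,8R)-keto ester (18 bearing CH2CO2t-Bu at C7 anti to the C8 hydroxyl), via dilithium alkoxide-enolate 20 (not isolated)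
Conditions: LDA (2.3 equiv), THF, −78 °C (18 added to the base); 19, −78 → −50 °C; AcOH, −78 °C
Reagents that add atoms: tert-butyl bromoacetate 19, BrCC(=O)OC(C)(C)C
Why: Proposed new method: two equivalents of LDA should give the alkoxide–enolate 20, in which oxide cannot leave (no E1cB) and C7 is the only enolisable α-carbon (C5 is vinylic), with lithium bridging the two oxygens in a six-membered chelate so that the bromide is attacked by C7 anti to the C8–C9 bond, which is also the outer face of the ring, giving the 7,8-anti product (7R); the closest known reaction type is the Fráter–Seebach alkylation of β-hydroxy ester dianions, carried over here to a β-hydroxy enone.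

Step 11
Reactants: 21 keto ester; 22 isobutyraldehyde
Product: 23 (3R,6R,7S,8R)-6-hydroxy-8-isobutyryloxy tert-butyl ester (O6 and O8 1,3-anti)
Conditions: SmI2 (0.3 equiv), 22 (6 equiv), THF, −10 °C, dark
Reagents that add atoms: isobutyraldehyde 22, CC(C)C=O
Why: In the Evans–Tishchenko reduction the samarium-bound hemiacetal of O8 and 22 passes its hydride to C6 through a chair-like bicyclic transition state with C5, C9 and C11 equatorial, which gives the 1,3-anti alcohol (6R), leaves the isobutyrate on O8 and keeps O6 free.

Step 12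
Reactants: 23 hydroxy tert-butyl ester
Product: 26 (3R,6R,7R,8R)-trans-fused 6,12-lactone with 8-isobutyrate and 3-OTBS, via bis-trimethylsilyl derivative 24 (not isolated), via hydroxy acid 25 (not isolated)
Conditions: TMSOTf, 2,6-lutidine, CH2Cl2, 0 °C; aq citric acid, THF, rt; DCC, DMAP (cat.), CH2Cl2, 0 °C
Reagents that add atoms: none
Why: Silyl triflate cleaves the tert-butyl ester without a strong protic acid that could trigger transannular cyclisation of the diene, and Steglich-type closure of the γ-hydroxy acid can only engage O6 because O8 is acylated, so no stereocentre is touched.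

Step 13
Reactants: 26 lactone; 27 Eschenmoser's salt
Product: 29 11-(dimethylaminomethyl) lactone (C11 epimers; this centre is removed in step 14), via lithium lactone enolate 28 (not isolated)
Conditions: LiN(SiMe3)2 (1.1 equiv), THF, −78 °C; 27, −78 → 0 °C
Reagents that add atoms: N,N-dimethylmethyleneiminium iodide 27, C=[N+](C)C.[I-]
Why: In this Mannich reaction of a lactone enolate, the silazide is basic enough for the lactone CH2 but reacts slowly with the less acidic, hindered isobutyrate CH, and C7 carries no leaving group.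

Step 14
Reactants: 29 Mannich base
Product: 31 α-methylene lactone with 8-isobutyrate and 3-OTBS, via quaternary ammonium iodide 30 (not isolated)
Conditions: MeI, CH2Cl2/MeOH, rt; aq NaHCO3, rt
Reagents that add atoms: none
Why: Exhaustive methylation followed by Hofmann-type elimination under bicarbonate is the standard mild release of an α-methylene-γ-lactone and removes the C11 centre.

Step 15
Reactants: 31 silyl ether
Product: 32 3-hydroxy α-methylene lactone
Conditions: HF·pyridine, pyridine, THF, 0 °C
Reagents that add atoms: none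
Why: Buffered fluoride desilylation frees the allylic alcohol without base that could add to the methylene lactone or move the ester.

Step 16
Reactants: 32 allylic alcohol
Product: 33 (6R,7R,8R)-3-oxo-1(10)E,4Z-dienolide
Conditions: Dess–Martin periodinane, pyridine, CH2Cl2, 0 °C
Reagents that add atoms: none
Why: Dess–Martin oxidation is neutral, so the enone forms without pulling the β,γ-alkene C1=C10 into conjugation, and it deactivates C4=C5 towards the last step.

Step 17
Reactants: 33 3-oxo dienolide
Product: 34 target (1R,6R,7R,8R,10R)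
Conditions: OsO4 (5 mol %), (DHQD)2PHAL (10 mol %), NMO (1.05 equiv), acetone/H2O, 0 °C
Reagents that add atoms: osmium tetroxide, O=[Os](=O)(=O)=O; N-methylmorpholine N-oxide, C[N+]1([O-])CCOCC1; water, O
Why: Ligand-accelerated OsO4 syn-dihydroxylation (Sharpless type) should select the strained, electron-rich E C1=C10 alkene over the enone and the acrylate-like methylene, suprafacial addition to the E alkene fixes the C1/C10 relation, and the absolute sense (1R,10R) follows from attack on the outer face of the alkene, which stands perpendicular to the ring with C14 on the side of the C7 arm as in peracid epoxidations of 1(10)E,4Z-germacranolides, reinforced by the DHQD ligand (H-1 south-east, C9 south-west in the mnemonic, attack from the top).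

**Compound list**

1 | (R)-carvone | CC1=CC[C@H](CC1=O)C(C)=C | starting material
2 | (1R,5R)-cis-carveol | CC1=CC[C@H](C[C@H]1O)C(C)=C | intermediate
3 | cis-carveol TBS ether | CC1=CC[C@H](C[C@H]1O[Si](C)(C)C(C)(C)C)C(C)=C | intermediate
4 | (4R,6R)-4-silyloxy-3-methyl-6-isopropenylcyclohex-2-enone | O=C1C=C(C)[C@H](O[Si](C)(C)C(C)(C)C)C[C@@H]1C(C)=C | intermediate
5 | 4-methoxybenzyl alcohol | COc1ccc(CO)cc1 | starting material
6 | trichloroethylene | ClC=C(Cl)Cl | starting material
7 | (E)-1,2-dichlorovinyl 4-methoxybenzyl ether | COc1ccc(CO/C(Cl)=C\Cl)cc1 | intermediate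
8 | lithium (4-methoxybenzyloxy)acetylide | [Li]C#COCc1ccc(OC)cc1 | intermediate
9 | ethynyl 4-methoxybenzyl ether | C#COCc1ccc(OC)cc1 | intermediate
10 | (E)-2-(4-methoxybenzyloxy)vinylzirconocene chloride (Cp drawn σ-bound) | COc1ccc(CO/C=C/[Zr](Cl)(C2C=CC=C2)C2C=CC=C2)cc1 | intermediate
11 | (E)-2-iodovinyl 4-methoxybenzyl ether | COc1ccc(CO/C=C/I)cc1 | intermediate
12 | (E)-2-(4-methoxybenzyloxy)vinyllithium | [Li]/C=C/OCc1ccc(OC)cc1 | intermediate
13 | (E)-2-(4-methoxybenzyloxy)vinylcerium dichloride | Cl[Ce](Cl)/C=C/OCc1ccc(OC)cc1 | intermediate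
14 | (1R,4R,6R)-trans-1,2-dialkenylcyclohexenol (oxy-Cope precursor) | COc1ccc(CO/C=C/[C@@]2(O)C=C(C)[C@H](O[Si](C)(C)C(C)(C)C)C[C@@H]2C(C)=C)cc1 | intermediate
15 | potassium alkoxide of 14 | [K+].COc1ccc(CO/C=C/[C@@]2([O-])C=C(C)[C@H](O[Si](C)(C)C(C)(C)C)C[C@@H]2C(C)=C)cc1 | intermediate
16 | potassium C6=C7 enolate of 17 (O cis to C8) | [K+].C1/C(C)=C/C[C@@H](O[Si](C)(C)C(C)(C)C)/C(C)=C\C(\[O-])=C\[C@@H]1OCc1ccc(OC)cc1 | intermediate
17 | ten-membered dienone, 3-OTBS, 8-OPMB, 1(10)E, 4Z | O=C1/C=C(/C)[C@H](O[Si](C)(C)C(C)(C)C)C/C=C(\C)C[C@@H](OCc2ccc(OC)cc2)C1 | intermediate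
18 | 8-hydroxy-6-ketone | O=C1/C=C(/C)[C@H](O[Si](C)(C)C(C)(C)C)C/C=C(\C)C[C@@H](O)C1 | intermediate
19 | tert-butyl bromoacetate | BrCC(=O)OC(C)(C)C | starting material
20 | dilithium C8-alkoxide C6-enolate | [Li+].[Li+].C1/C(C)=C/C[C@@H](O[Si](C)(C)C(C)(C)C)/C(C)=C\C(\[O-])=C\[C@@H]1[O-] | intermediate
21 | (3R,7R,8R)-7-(tert-butoxycarbonylmethyl)-8-hydroxy-6-ketone | O=C1/C=C(/C)[C@H](O[Si](C)(C)C(C)(C)C)C/C=C(\C)C[C@@H](O)[C@H]1CC(=O)OC(C)(C)C | intermediate
22 | isobutyraldehyde | CC(C)C=O | starting material
23 | 6-hydroxy-8-isobutyrate tert-butyl ester | O[C@@H]1/C=C(/C)[C@H](O[Si](C)(C)C(C)(C)C)C/C=C(\C)C[C@@H](OC(=O)C(C)C)[C@H]1CC(=O)OC(C)(C)C | intermediate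
24 | 6-O-TMS ether TMS ester | C[Si](C)(C)O[C@@H]1/C=C(/C)[C@H](O[Si](C)(C)C(C)(C)C)C/C=C(\C)C[C@@H](OC(=O)C(C)C)[C@H]1CC(=O)O[Si](C)(C)C | intermediate
25 | 6-hydroxy acid | O[C@@H]1/C=C(/C)[C@H](O[Si](C)(C)C(C)(C)C)C/C=C(\C)C[C@@H](OC(=O)C(C)C)[C@H]1CC(=O)O | intermediate
26 | trans-6,12-lactone, 8-isobutyrate, 3-OTBS | C1C(=O)O[C@@H]2/C=C(/C)[C@H](O[Si](C)(C)C(C)(C)C)C/C=C(\C)C[C@@H](OC(=O)C(C)C)[C@@H]12 | intermediate
27 | Eschenmoser's salt | C=[N+](C)C.[I-] | starting material
28 | lithium enolate of lactone 26 | [Li+].C1=C([O-])O[C@@H]2/C=C(/C)[C@H](O[Si](C)(C)C(C)(C)C)C/C=C(\C)C[C@@H](OC(=O)C(C)C)[C@@H]12 | intermediate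
29 | 11-(dimethylaminomethyl) lactone (C11 unassigned) | CN(C)CC1C(=O)O[C@@H]2/C=C(/C)[C@H](O[Si](C)(C)C(C)(C)C)C/C=C(\C)C[C@@H](OC(=O)C(C)C)[C@@H]12 | intermediate
30 | trimethylammonium iodide of 29 | C[N+](C)(C)CC1C(=O)O[C@@H]2/C=C(/C)[C@H](O[Si](C)(C)C(C)(C)C)C/C=C(\C)C[C@@H](OC(=O)C(C)C)[C@@H]12.[I-] | intermediate
31 | α-methylene lactone, 3-OTBS | C=C1C(=O)O[C@@H]2/C=C(/C)[C@H](O[Si](C)(C)C(C)(C)C)C/C=C(\C)C[C@@H](OC(=O)C(C)C)[C@@H]12 | intermediate
32 | α-methylene lactone, 3-OH | C=C1C(=O)O[C@@H]2/C=C(/C)[C@H](O)C/C=C(\C)C[C@@H](OC(=O)C(C)C)[C@@H]12 | intermediate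
33 | 3-oxo-1(10)E,4Z-dienolide | C=C1C(=O)O[C@@H]2/C=C(/C)C(=O)C/C=C(\C)C[C@@H](OC(=O)C(C)C)[C@@H]12 | intermediate
34 | CNP0124434.2 | C=C1C(=O)O[C@@H]2/C=C(/C)C(=O)C[C@@H](O)[C@](C)(O)C[C@@H](OC(=O)C(C)C)[C@@H]12 | target

**Totals**

Total step count: 17. Longest linear sequence: 14 steps (steps 1–3 and 7–17 from carvone; steps 4–17 from 4-methoxybenzyl alcohol give the same length).

**Steps most likely to fail**

1. Step 10 (proposed new method).
   - What may go wrong: retro-aldol opening of the strained lithium aldolate before the second deprotonation; deprotonation at the γ positions (C15, C3) instead of C7; attack of the C8 alkoxide on the new ester.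
   - Fallback (known chemistry): steps 9 and 10 are run in the reverse order, starting from 17.
   - With the PMB ether still on O8, 17 is enolised with LiN(SiMe3)2 in THF at −78 °C to the lithium enolate F1.
   - F1 is alkylated at once with 19 to the PMB-protected keto ester F2. This is a plain kinetic ketone enolate alkylation, and lithium held between the enolate oxygen and the ether oxygen should favour the same 7,8-anti sense.
   - DDQ as in step 9 then frees O8, and the route is rejoined at 21.

2. Step 8 (key step).
   - What may go wrong: E1cB expulsion of 4-methoxybenzyl oxide from the potassium enolate during the rearrangement; leakage through a boat transition state, which would erode the relay to C8.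
   - Fallback: the elimination is accepted, and C8–O is set by a catalyst instead of by chirality transfer. It starts from 14.
   - The rearrangement is left at room temperature until enolate 16 has lost its alkoxide, which gives the cross-conjugated trienone F3.
   - Copper-catalysed conjugate borylation (CuCl, NaOt-Bu, BINAP in the enantiomer matched to outer-face attack, B2pin2, MeOH, THF) adds boron to C8 of the less substituted enone and gives the β-boryl ketone F4.
   - NaBO3 in THF/H2O oxidises C–B with retention, and the route is rejoined at 18.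

3. Step 11.
   - What may go wrong: retro-aldol cleavage through the trivalent samarium aldolate; slow hemiacetal formation at the hindered C8 hydroxyl; acyl shift from O8 to O6 before lactonisation.
   - Fallback: reduction and acylation are separated, starting from 21.
   - Me4NBH(OAc)3 in AcOH/MeCN at −30 °C (hydroxyl-directed Evans–Saksena reduction, acidic medium, no alkoxide) gives the 1,3-anti diol F5.
   - TMSOTf/2,6-lutidine converts F5 into the persilylated ester F6, and aqueous citric acid gives the dihydroxy acid F7.
   - DCC/DMAP closes F7 onto O6, because O8 is held antiperiplanar to the acetic arm in the 7,8-anti series, and gives the 8-hydroxy lactone F8.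
   - Isobutyryl chloride, DMAP and pyridine then rejoin the route at 26.

**Further compounds**

F1 | step 10 | lithium C6=C7 enolate of 17 | [Li+].C1/C(C)=C/C[C@@H](O[Si](C)(C)C(C)(C)C)/C(C)=C\C(\[O-])=C\[C@@H]1OCc1ccc(OC)cc1
F2 | step 10 | (3R,7R,8R)-7-(tert-butoxycarbonylmethyl)-8-OPMB-6-ketone | O=C1/C=C(/C)[C@H](O[Si](C)(C)C(C)(C)C)C/C=C(\C)C[C@@H](OCc2ccc(OC)cc2)[C@H]1CC(=O)OC(C)(C)C
F3 | step 8 | (1(10)E,4Z,7E)-3-silyloxy trien-6-one | C1/C=C(\C)C/C=C/C(=O)/C=C(/C)[C@@H]1O[Si](C)(C)C(C)(C)C
F4 | step 8 | (3R,8R)-8-(pinacolatoboryl)-6-ketone | O=C1/C=C(/C)[C@H](O[Si](C)(C)C(C)(C)C)C/C=C(\C)C[C@@H](B2OC(C)(C)C(C)(C)O2)C1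
F5 | step 11 | (3R,6R,7R,8R)-6,8-anti-diol tert-butyl ester | O[C@@H]1/C=C(/C)[C@H](O[Si](C)(C)C(C)(C)C)C/C=C(\C)C[C@@H](O)[C@H]1CC(=O)OC(C)(C)C
F6 | step 11 | 6,8-bis-O-TMS ether TMS ester | C[Si](C)(C)O[C@@H]1/C=C(/C)[C@H](O[Si](C)(C)C(C)(C)C)C/C=C(\C)C[C@@H](O[Si](C)(C)C)[C@H]1CC(=O)O[Si](C)(C)C
F7 | step 11 | 6,8-dihydroxy acid | O[C@@H]1/C=C(/C)[C@H](O[Si](C)(C)C(C)(C)C)C/C=C(\C)C[C@@H](O)[C@H]1CC(=O)O
F8 | step 11 | 8-hydroxy trans-6,12-lactone | C1C(=O)O[C@@H]2/C=C(/C)[C@H](O[Si](C)(C)C(C)(C)C)C/C=C(\C)C[C@@H](O)[C@@H]12
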